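**Retrosynthetic overview**
Target 28 ← lactol oxidation, acylation, hydroboration and methylenation ← bridged cyclodec-4-en-10-one 20, in which the C15–O–C6 butenolide already spans C4 and C6 of the ten-membered carbocycle C1–C10.
Feature used: with a ketone drawn at C10, the chain C10–C1–C2–C3–C4=C5 is an oxy-Cope retron, and C5–C10 folds back into a cyclohexane oxygenated at C6, C8 and C10. The key disconnection is therefore C2–C3, made by anionic oxy-Cope rearrangement of the trans-1,2-dialkenylcyclohexanol 17 (vinyl on C10, alkoxymethylene lactone on C5, cis-fused through the C6 oxygen).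
17 ← vinyl addition at C10, formylation and O-benzylation at C4, lactone from C5 alkylation; C7–C11 from a 5-exo-dig radical closure out of an acetal tether on the C6 oxygen; ring and C6/C8 oxygens from D-(−)-quinic acid.
Ring order: cyclohexane (chiral pool) → oxolane acetal on O6/C7 (radical) → γ-lactone on O6/C5 with shift of the acetal to O8 → ten-membered ring and butenolide together (key step) → α-methylene lactone on O8/C7 (last step).

Key step: step 13

Remark: quinic acid C1, C2, C3, C4, C5, C6 become target carbons C10, C5, C6, C7, C8, C9, and all positions below use the target numbering; the C12 acetal centre is carried as a mixture of epimers, which is harmless because C12 ends as a lactone carbonyl.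

Step 1
Reactants: 1 D-(−)-quinic acid
Product: 2 quinide (quinic acid 1,5-lactone)
Conditions: TsOH·H2O (cat.), toluene/DMF, reflux, Dean–Stark
Reagents that add atoms: none
Why: Acid-catalysed lactonisation of the carboxyl group onto the cis hydroxyl (the later C8 oxygen) touches no stereocentre and locks the ring as a bicycle in which the later C6–OH is equatorial and the later C7–OH axial.

Step 2
Reactants: 3 3,3-diethoxyprop-1-yne
Product: 4 3-chloro-3-ethoxyprop-1-yne (racemic; used as the crude solution)
Conditions: AcCl (1.0 equiv), ZnBr2 (0.1 mol %), CH2Cl2, 0 °C → rt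
Reagents that add atoms: acetyl chloride, CC(Cl)=O
Why: Zinc-halide-catalysed exchange between an acetal and an acyl chloride is the standard preparation of α-chloro ethers and gives ethyl acetate as the only co-product.

Step 3
Reactants: 2 quinide; 4 3-chloro-3-ethoxyprop-1-yne
Product: 6 quinide C6–O (1-ethoxyprop-2-yn-1-yl) mixed acetal (acetal epimers), via dibutylstannylene acetal 5 (not isolated)
Conditions: Bu2SnO, toluene, reflux (Dean–Stark); then 4, Bu4NI (cat.), toluene, 0 °C → rt; aq. NaHCO3
Reagents that add atoms: dibutyltin oxide, CCCC[Sn](=O)CCCC (atoms stay in intermediate 5 only)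
Why: Stannylene-acetal-mediated O-alkylation of a ring cis-diol takes place at the equatorial oxygen (the C6 oxygen), here with an α-chloro ether as is known for chloromethyl ethers, and leaves the axial C7–OH and the tertiary OH free.

Step 4
Reactants: 6 quinide C6–O mixed acetal
Product: 7 C7 O-(imidazol-1-ylcarbothioyl) derivative of 6
Conditions: 1,1'-thiocarbonyldiimidazole, DMAP (cat.), ClCH2CH2Cl, 70 °C
Reagents that add atoms: 1,1'-thiocarbonyldiimidazole, S=C(n1ccnc1)n1ccnc1
Why: Thioacylation of the only secondary hydroxyl gives a Barton–McCombie radical precursor without any substitution at the doubly oxygen-flanked C7, and the hindered tertiary hydroxyl does not react.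

Step 5
Reactants: 7 C7 thiocarbonylimidazolide
Product: 8 tricyclic acetal (quinide carrying a cis-fused 2-ethoxy-3-methyleneoxolane across C6–O and C7)
Conditions: Bu3SnH, AIBN (cat.), toluene, 110 °C, slow addition at high dilution
Reagents that add atoms: none
Why: Barton–McCombie C–O homolysis gives the C7 radical, which closes 5-exo-dig onto the tethered alkyne on the tether face (away from the lactone bridge), so the new C7–C11 bond is cis to the C6 oxygen and trans to the C8 oxygen, and the vinyl radical is then reduced by the stannane.

Step 6
Reactants: 8 tricyclic acetal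
Product: 9 triol (C10 carbinol with hydroxymethyl group; free C8–OH)
Conditions: NaBH4, EtOH, 0 °C → rt
Reagents that add atoms: none
Why: Borohydride reduction of the strained α-hydroxy lactone to the diol is established for quinide derivatives and leaves the acetal and the alkene untouched.

Step 7
Reactants: 9 triol
Product: 10 β-hydroxy ketone (C10 ketone; C8–OH; oxolane acetal on O6/C7)
Conditions: NaIO4, THF/pH 7 buffer, 0 °C
Reagents that add atoms: none
Why: Periodate (Malaprade) cleavage of the 1,2-diol at C10 gives the ketone and formaldehyde and cannot touch the isolated C8 hydroxyl.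

Step 8
Reactants: 10 β-hydroxy ketone; 11 ethyl bromoacetate
Product: 12 keto ester with CH2CO2Et on C5 (C5 epimers)
Conditions: LiN(iPr)2 (2.2 equiv), THF, −78 °C; then 11, DMPU, −78 → −50 °C; aq. NH4Cl
Reagents that add atoms: none
Why: In the β-hydroxy ketone dianion the C8 lithium alkoxide directs the second deprotonation to the remote α′ carbon C5, and that enolate is C-alkylated by the reactive α-bromo ester at low temperature; the C5 configuration is corrected in step 9.

Step 9
Reactants: 12 keto ester
Product: 13 tricyclic keto lactone (cis-fused γ-lactone C15–O6 on C5/C6; trans-fused 2-ethoxy-3-methyleneoxolane C12–O8 on C7/C8)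
Conditions: CSA (0.2 equiv), 4 Å MS, CH2Cl2, rt → 40 °C
Reagents that add atoms: none
Why: Acid-catalysed transacetalisation moves the C12 acetal from the C6 oxygen to the C8 hydroxyl while the released C6–OH lactonises onto the ester, and because C5 epimerises through the enol and only the cis ester can close, both epimers converge on the cis-fused lactone with C4 cis to the C6 oxygen.

Step 10
Reactants: 13 tricyclic keto lactone; 14 vinylmagnesium bromide
Product: 15 C10 vinyl carbinol (OH cis to C4 and to the C6 oxygen; vinyl trans to C4)
Conditions: CeCl3 (anhydrous), 14, THF, −78 °C; AcOH, −78 °C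
Reagents that add atoms: none
Why: The organocerium reagent adds 1,2 to the ketone without enolising it or attacking the lactone, and on the chair locked by the trans-fused oxolane it enters from the equatorial side because the axial face is blocked by the 1,3-diaxial C6 oxygen, which sets C10 with the vinyl group trans to C4.

Step 11
Reactants: 15 C10 vinyl carbinol
Product: 16 α-hydroxymethylene lactone (formyl group on C4, enol form)
Conditions: LiN(iPr)2 (2.3 equiv), THF, −78 °C; HCO2Et, −78 → −20 °C; AcOH
Reagents that add atoms: ethyl formate, CCOC=O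
Why: Claisen formylation of the lactone lithium enolate at C4 gives the stabilised formyl-lactone enolate, the tertiary lithium alkoxide formed first being too unreactive at this temperature to attack the lactone.

Step 12
Reactants: 16 α-hydroxymethylene lactone
Product: 17 oxy-Cope precursor (E-[(4-methoxybenzyl)oxy]methylene lactone with free C10–OH)
Conditions: 4-MeOC6H4CH2Cl, K2CO3, Bu4NI (cat.), DMF, rt
Reagents that add atoms: 4-methoxybenzyl chloride, COc1ccc(CCl)cc1
Why: O-alkylation of the potassium enolate of an α-formyl lactone gives the E enol ether with the ether oxygen cis to C5 and anti to the lactone carbonyl, and carbonate does not deprotonate the tertiary alcohol.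

Step 13
Reactants: 17 oxy-Cope precursor
Product: 20 bridged cyclodec-4-en-10-one (butenolide across C4/C6; C3 4-methoxybenzyl ether), via potassium alkoxide 18 (not isolated), via potassium enolate 19 (not isolated)
Conditions: KH (1.1 equiv), 18-crown-6, THF, 0 °C → rt; AcOH, −78 °C
Reagents that add atoms: none
Why: KH with 18-crown-6 turns the tertiary alcohol into the free potassium alkoxide 18, and the oxido group accelerates a concerted, chair-like [3,3] sigmatropic shift in which C2–C3 forms while C5–C10 breaks, giving the C10 enolate 19 (anionic oxy-Cope rearrangement; the closest known reaction type is the ring expansion of trans-1,2-divinylcyclohexanols to E-cyclodec-5-enones). The ten-membered carbocycle is therefore closed by a four-atom ring expansion of the cyclohexane and not by end-to-end cyclisation, and in the same event the cis-fused alkylidene lactone becomes the butenolide that bridges C4 and C6. The trans-fused oxolane locks the chair in which the vinyl group on C10 and the lactone alkylidene on C5 are both equatorial and gauche, which is the geometry the chair transition state needs. Because the lactone ties C15 to the C6 oxygen, the new C4=C5 bond can only form with C15 and C6 cis, that is as the E-cyclodecene of the target. The single new stereocentre, C3, is fixed by suprafacial bonding on the face of the alkoxymethylene unit from which C10 departs, so the C5 configuration together with the E enol ether geometry (benzyloxy group cis to C5) gives the (3S) ether. The step needs the C10 alkoxide to react in preference to side paths: reversible acyl transfer from the C6 oxygen to the C10 oxygen is drained because only the C10 alkoxide can rearrange, enolate formation makes the shift irreversible, and a small excess of base, low temperature and a cold AcOH quench limit proton transfer from the butenolide C6–H and loss of the C3 ether.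

Step 14
Reactants: 20 bridged cyclodec-4-en-10-one
Product: 21 C10 exocyclic methylene compound
Conditions: Zn, CH2Br2, TiCl4 (preformed reagent), THF/CH2Cl2, 0 °C → rt
Reagents that add atoms: dibromomethane, BrCBr
Why: Takai–Lombardo methylenation converts the C10 ketone into the C10=C14 alkene under non-basic conditions, so the acidic butenolide C6–H and the allylic C3 ether are not exposed to an ylide and the lactone carbonyl is left alone.

Step 15
Reactants: 21 C10 methylene compound
Product: 23 C14 primary alcohol, via B-alkyl-9-borabicyclononane 22 (not isolated)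
Conditions: 9-BBN, THF, 0 °C → rt; then 30% H2O2, pH 7 phosphate buffer, 0 °C → rt
Reagents that add atoms: 9-borabicyclo[3.3.1]nonane, B1C2CCCC1CCC2 (atoms stay in intermediate 22 only); hydrogen peroxide, OO
Why: Anti-Markovnikov hydroboration–oxidation with the bulky borane should take the unhindered C10 methylene in preference to the oxolane methylene (flanked by the acetal carbon and the ring fusion) and is expected to deliver hydrogen to C10 from the outer face of the conformationally restricted ten-membered ring, which would give the (10R) centre.

Step 16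
Reactants: 23 C14 primary alcohol
Product: 24 C14 tert-butyldimethylsilyl ether
Conditions: tBuMe2SiCl, imidazole, DMF, rt
Reagents that add atoms: tert-butyldimethylsilyl chloride, CC(C)(C)[Si](C)(C)Cl
Why: Standard silylation of the only free hydroxyl masks C14–OH so that the C3 oxygen can be acylated alone.

Step 17
Reactants: 24 C14 silyl ether
Product: 25 C3 alcohol
Conditions: DDQ, CH2Cl2/pH 7 buffer, 0 °C → rt
Reagents that add atoms: none
Why: Oxidative cleavage of the 4-methoxybenzyl ether by DDQ frees the C3 hydroxyl without touching the silyl ether, the acetal or the electron-poor alkenes.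

Step 18
Reactants: 25 C3 alcohol
Product: 26 C3 isobutyrate
Conditions: (iPrCO)2O, DMAP, Et3N, CH2Cl2, 0 °C → rt
Reagents that add atoms: isobutyric anhydride, CC(C)C(=O)OC(=O)C(C)C
Why: DMAP-catalysed acylation of the secondary allylic alcohol installs the isobutyrate with retention, since the C3–O bond is not broken.

Step 19
Reactants: 26 C3 isobutyrate
Product: 27 lactol (C12 hemiacetal on O8; free C14–OH; anomers)
Conditions: 48% aq. HF, MeCN, 0 °C → rt
Reagents that add atoms: water, O
Why: Aqueous HF cleaves the primary silyl ether and hydrolyses the cyclic allylic ethyl acetal to the lactol, while the hindered isobutyrate and the two unsaturated lactone units are stable to brief aqueous acid.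

Step 20
Reactants: 27 lactol
Product: 28 CNP0332805.1 (target)
Conditions: MnO2, CH2Cl2, rt
Reagents that add atoms: none
Why: MnO2 oxidises the allylic lactol to the α-methylene γ-lactone on O8 and leaves the non-allylic primary C14 alcohol untouched, completing the target with all stereocentres already in place.

**Compound list**
1 | D-(−)-quinic acid | OC(=O)[C@]1(O)C[C@@H](O)[C@@H](O)[C@H](O)C1 | starting material
2 | quinide, (1S,3R,4R,5R)-1,3,4-trihydroxy-6-oxabicyclo[3.2.1]octan-7-one | O=C3[C@]1(O)C[C@@H](O)[C@@H](O)[C@H](O3)C1 | intermediate
3 | 3,3-diethoxyprop-1-yne | C#CC(OCC)OCC | starting material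
4 | 3-chloro-3-ethoxyprop-1-yne (racemic) | C#CC(Cl)OCC | intermediate
5 | dibutylstannylene acetal of the quinide cis-diol (C6–O and C7–O) | O=C3[C@]1(O)C[C@@H](O[Sn]4(CCCC)CCCC)[C@@H](O4)[C@H](O3)C1 | intermediate
6 | quinide C6–O (1-ethoxyprop-2-yn-1-yl) mixed acetal, acetal epimers | O=C3[C@]1(O)C[C@@H](OC(OCC)C#C)[C@@H](O)[C@H](O3)C1 | intermediate
7 | C7 O-(imidazol-1-ylcarbothioyl) derivative of 6 | O=C3[C@]1(O)C[C@@H](OC(OCC)C#C)[C@@H](OC(=S)n4ccnc4)[C@H](O3)C1 | intermediate
8 | tricyclic acetal: quinide with cis-fused 2-ethoxy-3-methyleneoxolane on C6–O/C7 (C7–C11 cis to C6–O) | O=C3[C@]1(O)C[C@@H](OC(OCC)C4=C)[C@@H]4[C@H](O3)C1 | intermediate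
9 | triol from lactone reduction of 8 (C10 hydroxymethyl carbinol, C8–OH) | OC[C@]1(O)C[C@@H](OC(OCC)C4=C)[C@@H]4[C@H](O)C1 | intermediate
10 | β-hydroxy ketone (C10 ketone, C8–OH, oxolane acetal on O6/C7) | O=C1C[C@@H](OC(OCC)C4=C)[C@@H]4[C@H](O)C1 | intermediate
11 | ethyl bromoacetate | CCOC(=O)CBr | starting material
12 | keto ester, 10 with CH2CO2Et on C5 (C5 epimers) | O=C1C(CC(=O)OCC)[C@@H](OC(OCC)C4=C)[C@@H]4[C@H](O)C1 | intermediate
13 | tricyclic keto lactone (cis γ-lactone on O6/C5, trans 2-ethoxy-3-methyleneoxolane on O8/C7) | O=C1C[C@@H](OC(OCC)C3=C)[C@H]3[C@@H]2OC(=O)C[C@H]12 | intermediate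
14 | vinylmagnesium bromide | C=C[Mg]Br | starting material
15 | C10 vinyl carbinol (OH cis to C4, vinyl trans to C4) | C=C[C@@]1(O)C[C@@H](OC(OCC)C3=C)[C@H]3[C@@H]2OC(=O)C[C@H]12 | intermediate
16 | α-hydroxymethylene lactone | C=C[C@@]1(O)C[C@@H](OC(OCC)C3=C)[C@H]3[C@@H]2OC(=O)C(=CO)[C@H]12 | intermediate
17 | oxy-Cope precursor, E-[(4-methoxybenzyl)oxy]methylene lactone | C=C[C@@]1(O)C[C@@H](OC(OCC)C3=C)[C@H]3[C@@H]2OC(=O)/C(=C/OCc4ccc(OC)cc4)[C@H]12 | intermediate
18 | potassium alkoxide of 17 | C=C[C@@]1([O-])C[C@@H](OC(OCC)C3=C)[C@H]3[C@@H]2OC(=O)/C(=C/OCc4ccc(OC)cc4)[C@H]12.[K+] | intermediate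
19 | potassium C10 enolate of 20 | C=C1C(OCC)O[C@@H]2CC([O-])=CC[C@H](OCc4ccc(OC)cc4)C3=C[C@@H](OC3=O)[C@@H]12.[K+] | intermediate
20 | bridged cyclodec-4-en-10-one (butenolide across C4/C6, (3S) 4-methoxybenzyl ether, oxolane acetal on O8/C7) | C=C1C(OCC)O[C@@H]2CC(=O)CC[C@H](OCc4ccc(OC)cc4)C3=C[C@@H](OC3=O)[C@@H]12 | intermediate
21 | C10 exocyclic methylene compound | C=C1C(OCC)O[C@@H]2CC(=C)CC[C@H](OCc4ccc(OC)cc4)C3=C[C@@H](OC3=O)[C@@H]12 | intermediate
22 | B-(C14-alkyl)-9-borabicyclo[3.3.1]nonane | C=C1C(OCC)O[C@@H]2C[C@H](CB5C6CCCC5CCC6)CC[C@H](OCc4ccc(OC)cc4)C3=C[C@@H](OC3=O)[C@@H]12 | intermediate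
23 | C14 primary alcohol, (10R) | C=C1C(OCC)O[C@@H]2C[C@H](CO)CC[C@H](OCc4ccc(OC)cc4)C3=C[C@@H](OC3=O)[C@@H]12 | intermediate
24 | C14 tert-butyldimethylsilyl ether | C=C1C(OCC)O[C@@H]2C[C@H](CO[Si](C)(C)C(C)(C)C)CC[C@H](OCc4ccc(OC)cc4)C3=C[C@@H](OC3=O)[C@@H]12 | intermediate
25 | C3 alcohol | C=C1C(OCC)O[C@@H]2C[C@H](CO[Si](C)(C)C(C)(C)C)CC[C@H](O)C3=C[C@@H](OC3=O)[C@@H]12 | intermediate
26 | C3 isobutyrate | C=C1C(OCC)O[C@@H]2C[C@H](CO[Si](C)(C)C(C)(C)C)CC[C@H](OC(=O)C(C)C)C3=C[C@@H](OC3=O)[C@@H]12 | intermediate
27 | lactol (C12 hemiacetal on O8, C14–OH free) | C=C1C(O)O[C@@H]2C[C@H](CO)CC[C@H](OC(=O)C(C)C)C3=C[C@@H](OC3=O)[C@@H]12 | intermediate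
28 | CNP0332805.1 | C=C1C(=O)O[C@@H]2C[C@H](CO)CC[C@H](OC(=O)C(C)C)C3=C[C@@H](OC3=O)[C@@H]12 | target

**Step count and risks**
Total step count: 20. Longest linear sequence: 19 steps (steps 1 and 3–20, from quinic acid); step 2 is a one-step side branch.

Steps most likely to fail:

1. Step 13 (key step). The lactone acyl group may shift reversibly from the C6 oxygen to the C10 alkoxide and hold the material in a form that cannot rearrange. After the shift, proton transfer from the butenolide C6–H to the enolate may be followed by loss of the C3 ether. The fallback sets out from 17 and comes back at 20 and avoids every anionic intermediate. The tertiary alcohol is silylated (Me3SiOTf, Et3N, CH2Cl2, −78 °C) to the trimethylsilyl ether F1. Heating (decalin, base-washed sealed tube, about 200 °C) should bring about the neutral siloxy-Cope rearrangement through the same locked chair to the trimethylsilyl enol ether F2. Buffered fluoride (Bu4NF, AcOH, THF, 0 °C) then releases ketone 20.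

2. Step 8. The C6 acetal oxygen may be lost by β-elimination from the C5 enolate during the C-alkylation, or proton exchange may move the enolate to C9. The fallback sets out from 10 and comes back at 13. The dianion is formed as before but trapped within minutes at −78 °C with Me3SiCl to give the bis(trimethylsilyl) compound F3 (C5=C10 silyl enol ether, C8 silyl ether). Atom-transfer radical alkylation with ethyl iodoacetate (Et3B, air, CH2Cl2, rt) adds the electrophilic α-ester radical to C5 of the electron-rich enol ether and, after loss of the silyl iodide, gives the C8 O-silyl keto ester F4. Under the conditions of step 9, F4 loses the silyl group to the released ethanol and gives 13.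

3. Step 15. Facial selectivity at C10 may be poor on the ten-membered ring, and the oxolane methylene may compete for the borane. The fallback sets out from 20 and comes back at 23, bypassing steps 14 and 15. Wittig homologation with Ph3P=CHOMe (from the phosphonium chloride and KN(SiMe3)2, THF, 0 °C) gives the methyl enol ether F5. Hg(OAc)2 in aqueous THF followed by KI unmasks the C14 aldehyde F6 under neutral conditions that spare the acetal. C10 is then α to the formyl group, so its configuration can be set by equilibration with a trace of DBU (CH2Cl2, 0 °C), the epimers being separable and recyclable through the aldehyde. NaBH4 at −78 °C reduces only the aldehyde and gives 23.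

**Further compounds**
F1 | step 13 | trimethylsilyl ether of 17 | C=C[C@@]1(O[Si](C)(C)C)C[C@@H](OC(OCC)C3=C)[C@H]3[C@@H]2OC(=O)/C(=C/OCc4ccc(OC)cc4)[C@H]12
F2 | step 13 | trimethylsilyl enol ether of 20 | C=C1C(OCC)O[C@@H]2CC(O[Si](C)(C)C)=CC[C@H](OCc4ccc(OC)cc4)C3=C[C@@H](OC3=O)[C@@H]12
F3 | step 8 | bis(trimethylsilyl) derivative of 10 (C5=C10 silyl enol ether, C8 silyl ether) | C[Si](C)(C)OC1=C[C@@H](OC(OCC)C4=C)[C@@H]4[C@H](O[Si](C)(C)C)C1
F4 | step 8 | C8 O-trimethylsilyl ether of 12 | O=C1C(CC(=O)OCC)[C@@H](OC(OCC)C4=C)[C@@H]4[C@H](O[Si](C)(C)C)C1
F5 | step 15 | C10 methoxymethylene enol ether from 20 | C=C1C(OCC)O[C@@H]2CC(=COC)CC[C@H](OCc4ccc(OC)cc4)C3=C[C@@H](OC3=O)[C@@H]12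
F6 | step 15 | C14 aldehyde, (10R) epimer | C=C1C(OCC)O[C@@H]2C[C@H](C=O)CC[C@H](OCc4ccc(OC)cc4)C3=C[C@@H](OC3=O)[C@@H]12
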